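| flask | starting material | free catalyst | time |
|---|---|---|---|
| epsilon | 300 mM | 3.00 mM |  |
| alpha | 300 mM | 6.00 mM |  |
| zeta | 600 mM | 3.00 mM |  |
| beta | 300 mM | 3.00 mM | 470 min |

| run | time / min | [target] / mM |
|---|---|---|
| epsilon run | 16 | 36.4 |
| epsilon run | 32 | 66.6 |
| epsilon run | 47 | 91.9 |
| epsilon run | 63 | 114.0 |
| epsilon run | 79 | 133.1 |
| alpha run | 16 | 52.6 |
| alpha run | 32 | 95.1 |
| alpha run | 47 | 124.5 |
| alpha run | 63 | 151.7 |
| alpha run | 79 | 170.8 |
| zeta run | 16 | 68.5 |
| zeta run | 32 | 127.2 |
| zeta run | 47 | 172.8 |
| zeta run | 63 | 218.0 |
| zeta run | 79 | 252.5 |

(standard deviation of a reading: 0.9 mM)

1. apparent order in [free catalyst] of the starting rate, round the charge of the epsilon run (the rate where two percent of its starting material have turned into target)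
2. apparent order in [starting material] of the starting rate, round the charge of the epsilon run (the rate where two percent of its starting material have turned into target) (one fixed amount of target, the same in the runs compared)
3. target in the beta run at 470 min, as a share of the starting material charged

- Overall: starting material -> target, with free catalyst as catalyst.
- Constant volume, constant temperature.
- Bound and free are read together.
- An order is taken over about fifteen percent of the charge, up and down.

- Early in the epsilon run, over the first 16 min, I read the average rate per unit of starting material, taken as the charge less the target, and this pseudo-first-order constant comes to 0.00808 min⁻¹. Over the same time the alpha run, with twice the free catalyst, gives 0.0120 min⁻¹, which is less than double.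
- I suppose that this constant is a sum of one part that grows in step with the catalyst and one part that ignores it. Twice the epsilon constant minus the alpha constant then gives 0.00412 min⁻¹, the catalyst-free clock, a reading that carries the scatter of 0.9 mM.
- This clock is about half of the epsilon constant, and for such a sum the local order in catalyst equals the catalysed share, which I put at 0.490. The forecast, at 0.58, is higher, and it reads the weak response differently: “much of the catalyst sits in an inactive reservoir”.
- Between 63 min and 79 min the epsilon constant reads 0.00677 min⁻¹, so the whole stands at 0.838 of its early reading. With the clock held fixed, the catalysed part stands at 0.669 of its early reading.
- The beta run repeats the epsilon charge, so I let the share not yet read as target at 79 min decay exponentially on the clock up to 470 min, with the catalysed part left out of this reckoning. This gives 88.9% of target, my own reckoning, beside the forecast's 90% and its order in starting material of 0.93.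

    free catalyst + starting material ⇌ catalyst-substrate complex, settled at all times (12.10 M⁻¹)
    catalyst-substrate complex + starting material ⇌ doubly bound catalyst, settled at all times (1.050 M⁻¹)
    doubly bound catalyst → target + catalyst-substrate complex (2.130 min⁻¹)
    2 starting material → homo dimer (0.003324 M⁻¹ min⁻¹)
    starting material → target (0.003972 min⁻¹)

- The beta run gives 85.1% of target, and the apparent orders round the epsilon charge are 0.51 in free catalyst and 1.0 in starting material, so the forecast stands within its margins, and the beta result lies 3.8 percentage points below my reckoning. The flask holds a homo dimer route, which takes starting material without giving target, and my single clock holds no such route. The catalysed share of 0.490, a reading from the first 16 min of the epsilon run, stands beside the order of 0.51 in free catalyst. In the zeta run, the clock started from the reading at 79 min, with the catalysed part again left out, puts target at half of the charge at 115 min, later than the 105 min that the zeta run gives.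

The runs were generated by integration for substances that don't exist; scatter was added.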